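The flavanone is disconnected at the C2–C3 bond of ring C. C3, the methylene next to the C4 carbonyl, is traced back to the carbon of a diazomethyl ketone, and C2, the benzylic carbon bonded to O1 and to ring B, to the CH2 group of an aryl benzyl ether. A chiral dirhodium carboxylate converts the diazoketone into a carbene that inserts into one diastereotopic C–H bond of this CH2 group, which O1 and ring B both activate, closing ring C and setting C2 in one operation. The precursor is a fully silyl-protected phloroglucinol diazoketone that already carries the (6R)-hydroxylated geranyl-type chain at the future C6 and a 3,4-bis(silyloxy)benzyl ether on the future O1.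

Key step: step 13

Remark: TBS = tert-butyldimethylsilyl, TIPS = triisopropylsilyl; locants 2–8, 4a, 8a and rings A, B, C are those of the flavanone, and doubly primed locants belong to the side chain.

Assumption: the enantiomer of Rh2(PTTL)4 that leads to the (2S) configuration can be assigned by a model run.

Step 1
Reactants: 1 geranyl acetate
Product: 2 (6R)-6,7-epoxygeranyl acetate
Conditions: Shi ketone derived from D-fructose (0.3 equiv), Oxone (2KHSO5·KHSO4·K2SO4), K2CO3, Bu4NHSO4 (cat.), MeCN–CH2(OMe)2 / aq. Na2B4O7 buffer, 0 °C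
Reagents that add atoms: Oxone (potassium peroxymonosulfate), [K+].[O-]S(=O)(=O)OO
Why: Shi asymmetric epoxidation: the chiral dioxirane formed from the D-fructose-derived ketone attacks the electron-richer 6,7-alkene (the 2,3-alkene is deactivated by the allylic acetate) through a spiro transition state that delivers oxygen to the face giving the (6R)-epoxide, which sets the carbinol stereocenter of the side chain.

Step 2
Reactants: 2 (6R)-6,7-epoxygeranyl acetate
Product: 3 (2E,6R)-6-hydroxy-3,7-dimethylocta-2,7-dien-1-yl acetate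
Conditions: Al(OiPr)3, toluene, reflux; aqueous work-up
Reagents that add atoms: none
Why: Aluminium isopropoxide-mediated isomerisation of a trisubstituted epoxide to an allylic alcohol: the aluminium-bound epoxide loses a proton from a geminal methyl group in a cyclic syn-elimination, so the tertiary C–O bond opens to the isopropenyl group while the C6–O bond and its (R) configuration stay untouched.

Step 3
Reactants: 3 (2E,6R)-6-hydroxy-3,7-dimethylocta-2,7-dien-1-yl acetate
Product: 4 TBS ether of 3
Conditions: TBSCl, imidazole, DMF, rt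
Reagents that add atoms: tert-butyldimethylsilyl chloride, C[Si](C)(Cl)C(C)(C)C
Why: Silylation of the secondary allylic alcohol (TBSCl, imidazole) masks the only O–H bond that would otherwise interfere with the bromide, the alkylation and the later carbene step.

Step 4
Reactants: 4 TBS ether of 3
Product: 5 (2E,6R)-6-(TBS-oxy)-3,7-dimethylocta-2,7-dien-1-ol
Conditions: K2CO3 (cat.), MeOH, 0 °C to rt
Reagents that add atoms: none
Why: Base-catalysed transesterification (methanolysis) removes the primary acetate without touching the secondary TBS ether.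

Step 5
Reactants: 5 (2E,6R)-6-(TBS-oxy)-3,7-dimethylocta-2,7-dien-1-ol
Product: 6 (2E,6R)-1-bromo-6-(TBS-oxy)-3,7-dimethylocta-2,7-diene
Conditions: CBr4, PPh3, CH2Cl2, 0 °C; used without delay
Reagents that add atoms: carbon tetrabromide, BrC(Br)(Br)Br
Why: Appel reaction: the primary allylic alcohol is displaced via its alkoxyphosphonium salt by bromide in an SN2 step at low temperature, which keeps the E geometry and avoids allylic transposition.

Step 6
Reactants: 7 3,4-dihydroxybenzaldehyde
Product: 8 3,4-bis(TBS-oxy)benzaldehyde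
Conditions: TBSCl (2.4 equiv), imidazole, DMF, rt
Reagents that add atoms: tert-butyldimethylsilyl chloride, C[Si](C)(Cl)C(C)(C)C
Why: Silylation of both phenols (TBSCl, imidazole) protects the catechol as base- and carbene-stable silyl ethers that fluoride removes at the end.

Step 7
Reactants: 8 3,4-bis(TBS-oxy)benzaldehyde
Product: 9 [3,4-bis(TBS-oxy)phenyl]methanol
Conditions: NaBH4, MeOH–THF, 0 °C
Reagents that add atoms: none
Why: Sodium borohydride reduction of the aldehyde gives the benzylic alcohol needed as the Mitsunobu partner, aryl silyl ethers being stable at 0 °C.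

Step 8
Reactants: 10 2,4,6-trihydroxyacetophenone (3 equiv, dried); 6 allylic bromide
Product: 11 3-C-alkylated 2,4,6-trihydroxyacetophenone (side chain at C3)
Conditions: DBU (1.5 equiv relative to 6), THF, 0 °C to rt
Reagents that add atoms: none
Why: Nuclear C-alkylation of the ambident phloroglucinol phenoxide with a soft allylic bromide (Friedel–Crafts-type C-allylation of an acylphloroglucinol); C3 and C5 of 10 are equivalent, so only one mono-C-alkyl product can form, and excess 10 suppresses double alkylation.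

Step 9
Reactants: 11 3-C-alkylated 2,4,6-trihydroxyacetophenone
Product: 12 4-O-TIPS ether of 11 (2-OH and 6-OH free)
Conditions: TIPSCl (1.05 equiv), Et3N (1.2 equiv), CH2Cl2, −40 °C to 0 °C
Reagents that add atoms: triisopropylsilyl chloride, CC(C)[Si](Cl)(C(C)C)C(C)C
Why: Acidity-controlled monosilylation: the 4-OH para to the acetyl group is the most acidic and is not tied up in the hydrogen bond to the carbonyl, so its ammonium phenoxide is silylated first by the bulky silyl chloride at low temperature.

Step 10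
Reactants: 12 4-O-TIPS ether of 11; 9 [3,4-bis(TBS-oxy)phenyl]methanol
Product: 13 6-O-[3,4-bis(TBS-oxy)benzyl] ether of 12 (2-OH free)
Conditions: PPh3, DIAD, THF, 0 °C to rt
Reagents that add atoms: none
Why: Mitsunobu etherification: of the two remaining phenols the 6-OH, flanked only by H and the acetyl group, is alkylated by the alkoxyphosphonium salt of 9, whereas the 2-OH is wedged between side chain and acetyl group and held in the hydrogen bond to the carbonyl.

Step 11
Reactants: 13 6-O-benzyl ether with free 2-OH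
Product: 14 2-O-TBS ether of 13 (fully protected methyl ketone)
Conditions: TBSOTf (1.3 equiv), 2,6-lutidine, CH2Cl2, −78 °C to 0 °C
Reagents that add atoms: tert-butyldimethylsilyl trifluoromethanesulfonate, C[Si](C)(OS(=O)(=O)C(F)(F)F)C(C)(C)C
Why: Silylation of the hindered, chelated phenol with the silyl triflate and 2,6-lutidine leaves no O–H bond and places at this ortho position a group with no C–H bond within reach of the later carbene.

Step 12
Reactants: 14 fully protected methyl ketone
Product: 16 aryl diazomethyl ketone, via trifluoroacetyl ketone 15 (not isolated)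
Conditions: LiN(SiMe3)2, THF, −78 °C; CF3CO2CH2CF3, −78 °C; aq. NH4Cl work-up; crude 15, then MsN3, Et3N, H2O (1 equiv), MeCN, rt
Reagents that add atoms: methanesulfonyl azide, CS(=O)(=O)N=[N+]=[N-] (supplies the two diazo nitrogens); 2,2,2-trifluoroethyl trifluoroacetate, O=C(OCC(F)(F)F)C(F)(F)F (its CF3CO group is carried only by 15)
Why: Danheiser detrifluoroacetylative diazo transfer: the kinetic lithium enolate of the methyl ketone is C-trifluoroacetylated, and the activated methylene of the resulting 1,3-diketone accepts the diazo group from the sulfonyl azide with loss of the trifluoroacetyl group as its N-sulfonyl amide.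

Step 13
Reactants: 16 aryl diazomethyl ketone
Product: 17 (2S)-flavanone bearing four TBS ethers and one TIPS ether
Conditions: Rh2(PTTL)4 (dirhodium tetrakis[N-phthaloyl-tert-leucinate], 1 mol %, enantiomer chosen for (2S)-17), CH2Cl2, 0 °C to rt, 16 added over 4 h by syringe pump (final 0.005 M)
Reagents that add atoms: none
Why: The dirhodium carboxylate extrudes N2 from 16 to give an electrophilic rhodium carbene at the future C3, which inserts into one of the two diastereotopic C–H bonds of the ortho O–CH2–aryl group through a three-centre, hydride-transfer-like transition state, forming the C3–C2 bond and delivering the hydrogen to C3. The closest known reaction type is the dirhodium-catalysed intramolecular C–H insertion of ortho-alkoxyaryl α-diazoketones to chroman-4-ones, including its enantioselective variants with chiral carboxylate ligands, and the related insertion into aryl benzyl ethers that gives 2-aryl-2,3-dihydrobenzofurans. Ring C is closed as a six-membered ring by 1,6-insertion (carbene carbon, C4, C4a, C8a, O1 and C2 in a six-membered cyclic transition state), the only insertion mode open because the fifth atom of that chain is the ether oxygen. The new stereocenter C2 is set under catalyst control: the chiral N-phthaloyl-tert-leucinate ligand sphere differentiates the pro-R and pro-S benzylic hydrogens, and the remote C6'' carbinol center has no influence. The step needs C–H insertion to win over oxonium-ylide formation with [1,2]-benzyl shift, over cyclopropanation of the two chain alkenes and over intermolecular reactions; this is secured by the C–H bond being activated twice (by O1 and by the electron-rich silyloxyaryl ring), by the low nucleophilicity of the aryl ether oxygen and the choice of a rhodium carboxylate instead of a copper catalyst, by the other ortho position carrying an OTBS group with no C–H bond within reach, by the alkenes being reachable only through rings of seven or more members, and by slow addition at high dilution.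

Step 14
Reactants: 17 (2S)-flavanone bearing four TBS ethers and one TIPS ether
Product: 18 target, (2S)-6-[(2E,6R)-6-hydroxy-3,7-dimethylocta-2,7-dien-1-yl]eriodictyol
Conditions: HF·pyridine (excess), pyridine, THF, 0 °C to rt; pH 7 phosphate buffer work-up
Reagents that add atoms: none
Why: Fluoride-mediated desilylation under buffered, non-basic conditions cleaves all five Si–O bonds without the base-induced ring opening to the chalcone that would epimerise C2 and without acid-induced cyclisation of the prenyl-type chain onto a neighbouring phenol.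

Compound list
1 | geranyl acetate, (2E)-3,7-dimethylocta-2,6-dien-1-yl acetate | CC(C)=CCC/C(C)=C/COC(C)=O | starting material
2 | (2E)-5-[(2R)-3,3-dimethyloxiran-2-yl]-3-methylpent-2-en-1-yl acetate | CC1(C)O[C@@H]1CC/C(C)=C/COC(C)=O | intermediate
3 | (2E,6R)-6-hydroxy-3,7-dimethylocta-2,7-dien-1-yl acetate | C=C(C)[C@H](O)CC/C(C)=C/COC(C)=O | intermediate
4 | (2E,6R)-6-[(tert-butyldimethylsilyl)oxy]-3,7-dimethylocta-2,7-dien-1-yl acetate | C=C(C)[C@H](O[Si](C)(C)C(C)(C)C)CC/C(C)=C/COC(C)=O | intermediate
5 | (2E,6R)-6-[(tert-butyldimethylsilyl)oxy]-3,7-dimethylocta-2,7-dien-1-ol | C=C(C)[C@H](O[Si](C)(C)C(C)(C)C)CC/C(C)=C/CO | intermediate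
6 | (2E,6R)-1-bromo-6-[(tert-butyldimethylsilyl)oxy]-3,7-dimethylocta-2,7-diene | C=C(C)[C@H](O[Si](C)(C)C(C)(C)C)CC/C(C)=C/CBr | intermediate
7 | 3,4-dihydroxybenzaldehyde | O=Cc1ccc(O)c(O)c1 | starting material
8 | 3,4-bis[(tert-butyldimethylsilyl)oxy]benzaldehyde | O=Cc1ccc(O[Si](C)(C)C(C)(C)C)c(O[Si](C)(C)C(C)(C)C)c1 | intermediate
9 | {3,4-bis[(tert-butyldimethylsilyl)oxy]phenyl}methanol | OCc1ccc(O[Si](C)(C)C(C)(C)C)c(O[Si](C)(C)C(C)(C)C)c1 | intermediate
10 | 2,4,6-trihydroxyacetophenone | CC(=O)c1c(O)cc(O)cc1O | starting material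
11 | 1-[3-{(2E,6R)-6-[(tert-butyldimethylsilyl)oxy]-3,7-dimethylocta-2,7-dien-1-yl}-2,4,6-trihydroxyphenyl]ethan-1-one | C=C(C)[C@H](O[Si](C)(C)C(C)(C)C)CC/C(C)=C/Cc1c(O)cc(O)c(C(C)=O)c1O | intermediate
12 | 1-[3-{(2E,6R)-6-[(tert-butyldimethylsilyl)oxy]-3,7-dimethylocta-2,7-dien-1-yl}-2,6-dihydroxy-4-[(triisopropylsilyl)oxy]phenyl]ethan-1-one | C=C(C)[C@H](O[Si](C)(C)C(C)(C)C)CC/C(C)=C/Cc1c(O[Si](C(C)C)(C(C)C)C(C)C)cc(O)c(C(C)=O)c1O | intermediate
13 | 1-[6-({3,4-bis[(tert-butyldimethylsilyl)oxy]phenyl}methoxy)-3-{(2E,6R)-6-[(tert-butyldimethylsilyl)oxy]-3,7-dimethylocta-2,7-dien-1-yl}-2-hydroxy-4-[(triisopropylsilyl)oxy]phenyl]ethan-1-one | C=C(C)[C@H](O[Si](C)(C)C(C)(C)C)CC/C(C)=C/Cc1c(O[Si](C(C)C)(C(C)C)C(C)C)cc(OCc2ccc(O[Si](C)(C)C(C)(C)C)c(O[Si](C)(C)C(C)(C)C)c2)c(C(C)=O)c1O | intermediate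
14 | 1-[6-({3,4-bis[(tert-butyldimethylsilyl)oxy]phenyl}methoxy)-2-[(tert-butyldimethylsilyl)oxy]-3-{(2E,6R)-6-[(tert-butyldimethylsilyl)oxy]-3,7-dimethylocta-2,7-dien-1-yl}-4-[(triisopropylsilyl)oxy]phenyl]ethan-1-one | C=C(C)[C@H](O[Si](C)(C)C(C)(C)C)CC/C(C)=C/Cc1c(O[Si](C(C)C)(C(C)C)C(C)C)cc(OCc2ccc(O[Si](C)(C)C(C)(C)C)c(O[Si](C)(C)C(C)(C)C)c2)c(C(C)=O)c1O[Si](C)(C)C(C)(C)C | intermediate
15 | 4,4,4-trifluoro-1-(aryl)butane-1,3-dione, aryl as in 14 (trifluoroacetyl ketone of 14) | C=C(C)[C@H](O[Si](C)(C)C(C)(C)C)CC/C(C)=C/Cc1c(O[Si](C(C)C)(C(C)C)C(C)C)cc(OCc2ccc(O[Si](C)(C)C(C)(C)C)c(O[Si](C)(C)C(C)(C)C)c2)c(C(=O)CC(=O)C(F)(F)F)c1O[Si](C)(C)C(C)(C)C | intermediate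
16 | 2-diazo-1-(aryl)ethan-1-one, aryl as in 14 (diazomethyl ketone) | C=C(C)[C@H](O[Si](C)(C)C(C)(C)C)CC/C(C)=C/Cc1c(O[Si](C(C)C)(C(C)C)C(C)C)cc(OCc2ccc(O[Si](C)(C)C(C)(C)C)c(O[Si](C)(C)C(C)(C)C)c2)c(C(=O)C=[N+]=[N-])c1O[Si](C)(C)C(C)(C)C | intermediate
17 | (2S)-2-{3,4-bis[(tert-butyldimethylsilyl)oxy]phenyl}-5-[(tert-butyldimethylsilyl)oxy]-6-{(2E,6R)-6-[(tert-butyldimethylsilyl)oxy]-3,7-dimethylocta-2,7-dien-1-yl}-7-[(triisopropylsilyl)oxy]-2,3-dihydro-4H-chromen-4-one | C=C(C)[C@H](O[Si](C)(C)C(C)(C)C)CC/C(C)=C/Cc1c(O[Si](C(C)C)(C(C)C)C(C)C)cc2c(c1O[Si](C)(C)C(C)(C)C)C(=O)C[C@@H](c1ccc(O[Si](C)(C)C(C)(C)C)c(O[Si](C)(C)C(C)(C)C)c1)O2 | intermediate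
18 | (2S)-2-(3,4-dihydroxyphenyl)-5,7-dihydroxy-6-[(2E,6R)-6-hydroxy-3,7-dimethylocta-2,7-dien-1-yl]-2,3-dihydro-4H-chromen-4-one | C=C(C)[C@H](O)CC/C(C)=C/Cc1c(O)cc2c(c1O)C(=O)C[C@@H](c1ccc(O)c(O)c1)O2 | target

Total step count: 14. Longest linear sequence: 12 steps (steps 1–5, then steps 8–14).

Steps most likely to fail

Step 13. The carbene may attack the benzylic ether oxygen instead of the C–H bond (oxonium ylide, then [1,2]-benzyl shift), may add to a chain alkene, or the catalyst may discriminate the two benzylic hydrogens poorly. The fallback sets out from 14 and uses a cation instead of a carbene. The lithium enolate of 14 (LiN(SiMe3)2, THF, −78 °C) is O-acetylated with Ac2O to the enol acetate F1. DDQ with 2,6-dichloropyridine and LiClO4 in 1,2-dichloroethane then removes hydride from the electron-rich benzylic ether CH2 (oxidative C–H cleavage, the step that also underlies DDQ removal of 4-alkoxybenzyl ethers). The aryloxy-stabilised benzylic cation is captured by the enol acetate in a 6-endo cyclisation that forms the same C2–C3 bond with loss of the acetyl group. No element controls C2 in this closure, so 17 is expected together with its (2R)-epimer F2, from which it is separated by preparative HPLC on a chiral stationary phase. The fallback comes back to the route at 17.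

Step 9. The silylation may spread over the 4- and 6-hydroxyls or run on to a bis-silyl ether. The fallback sets out from 11 and needs no discrimination between these two hydroxyls. Mitsunobu etherification with 2.2 equiv of 9 converts both into 3,4-bis(silyloxy)benzyl ethers, the bis-ether F3; the 2-OH stays free for the reasons given in step 10. TBSOTf and 2,6-lutidine give the silyl ether F4. Diazo transfer as in step 12 leads through the trifluoroacetyl ketone F5 (not isolated) to the diazoketone F6. Rh2(PTTL)4, used as whichever enantiomer delivers the (2S) configuration, then gives the flavanone F7, since only the ortho ether lies within reach of the carbene. HF·pyridine removes the six silyl groups to give the 7-O-(3,4-dihydroxybenzyl) ether F8 (not isolated). Brief exposure to pH 7.5 phosphate buffer containing 2-mercaptoethanol lets this 4-hydroxybenzyl aryl ether fragment by 1,6-elimination, with the thiol trapping the quinone methide, and the fallback comes back to the route at 18. The price is a short, mildly basic period for the free flavanone, during which C2 must be watched for epimerisation.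

Step 8. O-Alkylation, double C-alkylation and SN2' attack may compete with the wanted mono-C-alkylation. The fallback sets out from 5 and replaces the bromide by a π-allylpalladium electrophile. Methyl chloroformate and pyridine give the allylic methyl carbonate F9, which reacts with 10 and Pd(PPh3)4 in THF in a Tsuji–Trost allylation. The soft carbon nucleophile should attack the less substituted allyl terminus with retention of the E geometry, and any aryl allyl ether formed re-ionises under the catalyst, so the C-allyl product should accumulate. The fallback comes back to the route at 11.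

Further compounds
F1 | step 13 | 1-(aryl)ethenyl acetate, aryl as in 14 (enol acetate of 14) | C=C(C)[C@H](O[Si](C)(C)C(C)(C)C)CC/C(C)=C/Cc1c(O[Si](C(C)C)(C(C)C)C(C)C)cc(OCc2ccc(O[Si](C)(C)C(C)(C)C)c(O[Si](C)(C)C(C)(C)C)c2)c(C(=C)OC(C)=O)c1O[Si](C)(C)C(C)(C)C
F2 | step 13 | (2R)-epimer of 17 | C=C(C)[C@H](O[Si](C)(C)C(C)(C)C)CC/C(C)=C/Cc1c(O[Si](C(C)C)(C(C)C)C(C)C)cc2c(c1O[Si](C)(C)C(C)(C)C)C(=O)C[C@H](c1ccc(O[Si](C)(C)C(C)(C)C)c(O[Si](C)(C)C(C)(C)C)c1)O2
F3 | step 9 | 1-[4,6-bis({3,4-bis[(tert-butyldimethylsilyl)oxy]phenyl}methoxy)-3-{(2E,6R)-6-[(tert-butyldimethylsilyl)oxy]-3,7-dimethylocta-2,7-dien-1-yl}-2-hydroxyphenyl]ethan-1-one | C=C(C)[C@H](O[Si](C)(C)C(C)(C)C)CC/C(C)=C/Cc1c(OCc2ccc(O[Si](C)(C)C(C)(C)C)c(O[Si](C)(C)C(C)(C)C)c2)cc(OCc2ccc(O[Si](C)(C)C(C)(C)C)c(O[Si](C)(C)C(C)(C)C)c2)c(C(C)=O)c1O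
F4 | step 9 | 2-O-TBS ether of F3 | C=C(C)[C@H](O[Si](C)(C)C(C)(C)C)CC/C(C)=C/Cc1c(OCc2ccc(O[Si](C)(C)C(C)(C)C)c(O[Si](C)(C)C(C)(C)C)c2)cc(OCc2ccc(O[Si](C)(C)C(C)(C)C)c(O[Si](C)(C)C(C)(C)C)c2)c(C(C)=O)c1O[Si](C)(C)C(C)(C)C
F5 | step 9 | trifluoroacetyl ketone of F4 | C=C(C)[C@H](O[Si](C)(C)C(C)(C)C)CC/C(C)=C/Cc1c(OCc2ccc(O[Si](C)(C)C(C)(C)C)c(O[Si](C)(C)C(C)(C)C)c2)cc(OCc2ccc(O[Si](C)(C)C(C)(C)C)c(O[Si](C)(C)C(C)(C)C)c2)c(C(=O)CC(=O)C(F)(F)F)c1O[Si](C)(C)C(C)(C)C
F6 | step 9 | diazomethyl ketone of F4 | C=C(C)[C@H](O[Si](C)(C)C(C)(C)C)CC/C(C)=C/Cc1c(OCc2ccc(O[Si](C)(C)C(C)(C)C)c(O[Si](C)(C)C(C)(C)C)c2)cc(OCc2ccc(O[Si](C)(C)C(C)(C)C)c(O[Si](C)(C)C(C)(C)C)c2)c(C(=O)C=[N+]=[N-])c1O[Si](C)(C)C(C)(C)C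
F7 | step 9 | (2S)-7-({3,4-bis[(tert-butyldimethylsilyl)oxy]phenyl}methoxy)-2-{3,4-bis[(tert-butyldimethylsilyl)oxy]phenyl}-5-[(tert-butyldimethylsilyl)oxy]-6-{(2E,6R)-6-[(tert-butyldimethylsilyl)oxy]-3,7-dimethylocta-2,7-dien-1-yl}-2,3-dihydro-4H-chromen-4-one | C=C(C)[C@H](O[Si](C)(C)C(C)(C)C)CC/C(C)=C/Cc1c(OCc3ccc(O[Si](C)(C)C(C)(C)C)c(O[Si](C)(C)C(C)(C)C)c3)cc2c(c1O[Si](C)(C)C(C)(C)C)C(=O)C[C@@H](c1ccc(O[Si](C)(C)C(C)(C)C)c(O[Si](C)(C)C(C)(C)C)c1)O2
F8 | step 9 | 7-O-(3,4-dihydroxybenzyl) ether of 18 | C=C(C)[C@H](O)CC/C(C)=C/Cc1c(OCc3ccc(O)c(O)c3)cc2c(c1O)C(=O)C[C@@H](c1ccc(O)c(O)c1)O2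
F9 | step 8 | (2E,6R)-6-[(tert-butyldimethylsilyl)oxy]-3,7-dimethylocta-2,7-dien-1-yl methyl carbonate | C=C(C)[C@H](O[Si](C)(C)C(C)(C)C)CC/C(C)=C/COC(=O)OC
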